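The numbers in the tables are calculated for an exercise, noise included.

Time is what your quick number hangs on, and your hunch that the flask opens on uncatalysed product looks sound to me at the early time.

| setting | cedar | alder | flask |
|---|---|---|---|
| starting material | 1.5 M | 1.5 M | 1.5 M |
| reagent | 1.65 M | 1.65 M | 1.65 M |
| free catalyst | 1.5 mM | 2.2 mM | 3.0 mM |
| second catalyst | 300 mM | 300 mM | 300 mM |
| remark | run made earlier | run made earlier |  |
| time |  |  | 10 h |

- cedar (time / h: uncatalysed product / %, target / %, starting material / %): 0.333: 30.2, 11.9, 48.4; 1.00: 45.4, 28.9, 21.8; 1.50: 49.3, 35.4, 13.3; 2.50: 53.0, 39.0, 6.8; 4.00: 55.1, 41.6, 3.4; 5.00: 54.9, 41.5, 1.6; 6.00: 55.0, 43.9, 1.4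
- alder (time / h: uncatalysed product / %, target / %, starting material / %): 0.333: 27.5, 16.5, 45.1; 1.00: 42.8, 33.5, 18.9; 1.50: 45.4, 37.8, 13.0; 2.50: 48.8, 44.4, 6.4; 4.00: 50.2, 45.9, 2.5; 5.00: 51.3, 47.0, 1.1; 6.00: 51.4, 47.6, 1.2

(scatter of a reading: 0.5 percentage points)

- the analysis behind the earlier runs scatters by 0.5 percentage points, standard deviation

- share of uncatalysed product in uncatalysed product plus target at 1.5 min
- share of uncatalysed product in uncatalysed product plus target at 10 h

From cedar to alder, the ratio of target to uncatalysed product at the first reading rises by a factor 1.52, while [free catalyst] rises by 1.47, so I scale that ratio with [free catalyst]. Target comes after a lag (an induction period) and uncatalysed product starts at once, so I scale it with time too: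

ratio in the flask at 1.5 min = 0.600 × 3.0 mM/2.2 mM × 1.5 min/0.333 h = 0.0614

This 0.0614 is the opening ratio, [target] over [uncatalysed product] in the first minutes, and it gives a share of 94.2 %. But alder's ratio per hour falls from 1.80 h⁻¹ at the first reading to 0.783 h⁻¹ at the second, so the opening is steeper than my line, and I hold that share as high. For 10 h I add nothing to the forecast.

The forecast gives 96 % (91.5 % to 98.5 %) at 1.5 min and 48.7 % (46.5 % to 50.3 %) at 10 h, saying “Target therefore has a lag, while uncatalysed product starts immediately.” Its early figure is higher than mine.

The flask gives 89.9 % at 1.5 min and 48.8 % at 10 h.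

    reagent + catalyst intermediate → second catalyst + target (k = 0.237 M⁻¹ s⁻¹)
    starting material + reagent → uncatalysed product (k = 2.75 × 10⁻⁴ M⁻¹ s⁻¹)
    second catalyst + open intermediate ⇌ catalyst intermediate (K = 0.0351 M⁻¹, k = 0.00914 M⁻¹ s⁻¹)
    starting material + free catalyst ⇌ free catalyst + open intermediate (K = 0.320, k = 0.261 M⁻¹ s⁻¹)

The flask's opening ratio comes to 0.112, about twice my 0.0614, so the scaling from the first readings ran low, as the bend in alder warned. Part of the early share is catalyst intermediate falling back to second catalyst and open intermediate: with that back step struck out, the share at 1.5 min is 84.8 % against 89.9 %. Target goes through second catalyst, so for a neighbour flask charged with 1.2 M of it, I scale the opening ratio by 4.00, and since my 0.0614 ran low I start from the flask's 0.112, which gives 0.450, a share of 69.0 %; computed, that neighbour gives 71.8 %.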